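**Plan**

- Retrosynthetic cuts: (a) the imidazole C5–CH2(aryl) bond, made last; (b) the exocyclic N–C bond to the dehydrohydantoin, which comes from 1-methylparabanic acid; (c) N1–C2 and N3–C4 of the 2-aminoimidazole, from an α-(methylamino)ketone and cyanamide; (d) the ketone C–CH2Ar bond, from Boc-sarcosine Weinreb amide and 4-methoxybenzyl Grignard.
- Enabling feature: the C5 substituent is a hydroquinone whose benzylic carbon is ortho to an OH. That ring is the aromatised adduct of the o-quinone methide tautomer of 2,3-dimethoxy-5-methyl-1,4-benzoquinone (coenzyme Q0, its C5-methyl next to the C4 carbonyl). C5 is the only unsubstituted, enamine-like carbon of the 2-aminoimidazole.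
- Forward order: chain assembly (steps 1–3), imidazole ring (step 4), dehydrohydantoin ring attached (step 5), union with the quinone, which becomes the hydroquinone ring in the same event (step 6). No protecting group is carried beyond step 3.
- Stereochemistry: none to set.

Key step: step 6

Remark: the target SMILES contains no stereocentre or other stereogenic element, so the compound is achiral and the route needs no stereocontrol. Compounds 1, 4 (THF solution), 9 and 12 are taken as purchased.

**Route**

Step 1
Reactants: 1 N-Boc-sarcosine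
Product: 3 tert-butyl N-{2-[methoxy(methyl)amino]-2-oxoethyl}-N-methylcarbamate, via tert-butyl N-[2-(1H-imidazol-1-yl)-2-oxoethyl]-N-methylcarbamate 2 (not isolated)
Conditions: CDI, CH2Cl2, 0 °C to rt; then MeNH(OMe)·HCl, rt
Reagents that add atoms: N,O-dimethylhydroxylamine hydrochloride, CNOC.Cl
Why: CDI should activate the acid as the acyl imidazolide 2, which is aminolysed by N,O-dimethylhydroxylamine (standard Weinreb amide formation).

Step 2
Reactants: 3 tert-butyl N-{2-[methoxy(methyl)amino]-2-oxoethyl}-N-methylcarbamate; 4 (4-methoxybenzyl)magnesium chloride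
Product: 5 tert-butyl N-[3-(4-methoxyphenyl)-2-oxopropyl]-N-methylcarbamate
Conditions: THF, −10 to 0 °C; aq NH4Cl
Reagents that add atoms: none
Why: Weinreb ketone synthesis; the Grignard reagent should add once to give a chelated tetrahedral intermediate that collapses to the ketone only on work-up, and the N-methyl carbamate has no acidic N–H.

Step 3
Reactants: 5 tert-butyl N-[3-(4-methoxyphenyl)-2-oxopropyl]-N-methylcarbamate
Product: 6 1-(4-methoxyphenyl)-3-(methylamino)propan-2-one hydrochloride
Conditions: 4 M HCl in dioxane, rt
Reagents that add atoms: hydrogen chloride, Cl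
Why: Acidolysis of the Boc carbamate (loss of isobutene and CO2) should give the α-aminoketone as its hydrochloride, the form in which it cannot self-condense.

Step 4
Reactants: 6 1-(4-methoxyphenyl)-3-(methylamino)propan-2-one hydrochloride
Product: 8 4-(4-methoxybenzyl)-1-methyl-1H-imidazol-2-amine, via 1-[3-(4-methoxyphenyl)-2-oxopropyl]-1-methylguanidine hydrochloride 7 (not isolated)
Conditions: H2NCN (excess), H2O, pH 4.5, 95 °C; then aq NaOH
Reagents that add atoms: cyanamide, N#CN
Why: Marckwald-type 2-aminoimidazole synthesis; the secondary amine should add to cyanamide to give guanidine 7, whose NH2 condenses with the ketone and dehydrates to the aromatic ring, placing methyl on N1 and the anisylmethyl group on C4 and leaving C5 free.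

Step 5
Reactants: 8 4-(4-methoxybenzyl)-1-methyl-1H-imidazol-2-amine; 9 1-methylparabanic acid
Product: 11 5-{[4-(4-methoxybenzyl)-1-methyl-1H-imidazol-2-yl]amino}-3-methyl-3H-imidazole-2,4-dione, via 1-methyl-4-[(trimethylsilyl)oxy]-1H-imidazole-2,5-dione 10 (not isolated)
Conditions: 9, BSA, MeCN, 80 °C; then 8, PhMe, 110 °C; MeOH/H2O work-up
Reagents that add atoms: none
Why: BSA should convert 9 into its O-silyl lactim 10, and addition–elimination of the exocyclic amine of 8 at the silyloxy-imine carbon (C4, next to the unsubstituted nitrogen) with loss of trimethylsilanol gives the dehydrohydantoin, the established way from naamine-type 2-aminoimidazoles to naamidines.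

Step 6
Reactants: 11 5-{[4-(4-methoxybenzyl)-1-methyl-1H-imidazol-2-yl]amino}-3-methyl-3H-imidazole-2,4-dione; 12 coenzyme Q0 (2,3-dimethoxy-5-methyl-1,4-benzoquinone)
Product: 14 naamidine E, via 4-hydroxy-2,3-dimethoxy-6-methylidenecyclohexa-2,4-dien-1-one 13 (not isolated)
Conditions: 11 (1.2 equiv), DBU (1.0 equiv), degassed MeCN, Ar, 0 °C to rt, 12 (1.0 equiv) added over 6 h; then AcOH, aq Na2S2O4
Reagents that add atoms: none
Why: Proposed new method: the DBU salt of 11 (an amidinate whose charge is relayed through C2=N3 and C4=C5 to C5) should act as base on 12 and remove a proton from the C5-methyl group, which is vinylogous to the C1 carbonyl; O-protonation gives the o-quinone methide 13, whose exocyclic CH2 is attacked by imidazole C5 in a 1,4-addition that aromatises the six-membered ring to the hydroquinone, and loss of the C5 proton restores the imidazole. The closest known reaction types are the base-induced tautomerisation of alkyl-1,4-benzoquinones to o-quinone methides (side-chain amination of methylquinones, chromenol formation from prenylquinones) and the conjugate addition of indoles, enamines and phenols to o-quinone methides. No ring is closed and no stereocentre is formed. The step needs C–C over N–C bond formation and reaction through 13 instead of attack on the nucleus of 12: C5 is the only free ring carbon, N-adducts of o-quinone methides are o-hydroxybenzyl amidines that revert by retro-Michael loss while the C–C bond is permanent, and 13 is far more electrophilic than 12, both of whose carbonyl groups are vinylogous esters. Slow addition keeps 12 and 13 dilute, which disfavours the second-order self-condensation of the quinone and limits hydrogen exchange with the product, and the dithionite quench should return any product oxidised by 12 to the hydroquinone.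

**Compound list**

1 | N-Boc-sarcosine [N-(tert-butoxycarbonyl)-N-methylglycine] | CN(CC(=O)O)C(=O)OC(C)(C)C | starting material
2 | tert-butyl N-[2-(1H-imidazol-1-yl)-2-oxoethyl]-N-methylcarbamate (not isolated) | CN(CC(=O)n1ccnc1)C(=O)OC(C)(C)C | intermediate
3 | tert-butyl N-{2-[methoxy(methyl)amino]-2-oxoethyl}-N-methylcarbamate | CON(C)C(=O)CN(C)C(=O)OC(C)(C)C | intermediate
4 | (4-methoxybenzyl)magnesium chloride | COc1ccc(C[Mg]Cl)cc1 | starting material
5 | tert-butyl N-[3-(4-methoxyphenyl)-2-oxopropyl]-N-methylcarbamate | COc1ccc(CC(=O)CN(C)C(=O)OC(C)(C)C)cc1 | intermediate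
6 | 1-(4-methoxyphenyl)-3-(methylamino)propan-2-one hydrochloride | COc1ccc(CC(=O)CNC)cc1.Cl | intermediate
7 | 1-[3-(4-methoxyphenyl)-2-oxopropyl]-1-methylguanidine hydrochloride (not isolated) | COc1ccc(CC(=O)CN(C)C(N)=N)cc1.Cl | intermediate
8 | 4-(4-methoxybenzyl)-1-methyl-1H-imidazol-2-amine | COc1ccc(Cc2cn(C)c(N)n2)cc1 | intermediate
9 | 1-methylparabanic acid (1-methylimidazolidine-2,4,5-trione) | CN1C(=O)NC(=O)C1=O | starting material
10 | 1-methyl-4-[(trimethylsilyl)oxy]-1H-imidazole-2,5-dione (not isolated) | CN1C(=O)N=C(O[Si](C)(C)C)C1=O | intermediate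
11 | 5-{[4-(4-methoxybenzyl)-1-methyl-1H-imidazol-2-yl]amino}-3-methyl-3H-imidazole-2,4-dione | COc1ccc(Cc2cn(C)c(NC3=NC(=O)N(C)C3=O)n2)cc1 | intermediate
12 | coenzyme Q0 (2,3-dimethoxy-5-methyl-1,4-benzoquinone) | COC1=C(OC)C(=O)C(C)=CC1=O | starting material
13 | 4-hydroxy-2,3-dimethoxy-6-methylidenecyclohexa-2,4-dien-1-one (not isolated) | C=C1C=C(O)C(OC)=C(OC)C1=O | intermediate
14 | naamidine E, 5-{[5-(2,5-dihydroxy-3,4-dimethoxybenzyl)-4-(4-methoxybenzyl)-1-methyl-1H-imidazol-2-yl]amino}-3-methyl-3H-imidazole-2,4-dione | COc1ccc(Cc2nc(NC3=NC(=O)N(C)C3=O)n(C)c2Cc2cc(O)c(OC)c(OC)c2O)cc1 | target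

**Totals and risks**

Total step count: 6. Longest linear sequence: 6 steps (1 to 14).

Steps most likely to fail:

Step 6 (proposed new method). Several processes could defeat it:
- The amidinate could add directly to the quinone nucleus, at the free C6 position or with displacement of a methoxy group, faster than through the tautomer.
- Hydrogen exchange between the product hydroquinone and unconsumed quinone could drain the quinone and expose oxidised product to base.
- A second alkylation could occur at the free arene position of the product.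

The fallback uses halogen–metal exchange, aldehyde addition and ionic deoxygenation, all known on 1-methylimidazoles of this kind. It sets out from 8 and comes back to the route at 14.
- Condensation of 8 with DMF dimethyl acetal should give N'-[4-(4-methoxybenzyl)-1-methyl-1H-imidazol-2-yl]-N,N-dimethylformimidamide F1.
- NBS in THF at −78 °C should brominate the free C5 position to give N'-[5-bromo-4-(4-methoxybenzyl)-1-methyl-1H-imidazol-2-yl]-N,N-dimethylformimidamide F2.
- The aryl partner comes from purchased 2,3-dimethoxy-1,4-benzoquinone. Dithionite reduction gives 2,3-dimethoxybenzene-1,4-diol F3. MOMCl/i-Pr2NEt gives 2,3-dimethoxy-1,4-bis(methoxymethoxy)benzene F4. Ortho-lithiation (n-BuLi, TMEDA) and DMF quench gives 3,4-dimethoxy-2,5-bis(methoxymethoxy)benzaldehyde F5.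
- Bromine–lithium exchange on F2 (n-BuLi, THF, −78 °C) and addition to F5 should give the racemic carbinol N'-[5-{[3,4-dimethoxy-2,5-bis(methoxymethoxy)phenyl](hydroxy)methyl}-4-(4-methoxybenzyl)-1-methyl-1H-imidazol-2-yl]-N,N-dimethylformimidamide F6.
- Et3SiH/TFA should remove the doubly activated hydroxyl group and both MOM groups to give N'-[5-(2,5-dihydroxy-3,4-dimethoxybenzyl)-4-(4-methoxybenzyl)-1-methyl-1H-imidazol-2-yl]-N,N-dimethylformimidamide F7.
- Hydrazine hydrate in EtOH should free 2-{[2-amino-4-(4-methoxybenzyl)-1-methyl-1H-imidazol-5-yl]methyl}-5,6-dimethoxybenzene-1,4-diol F8.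
- Condensation of F8 with 9/BSA under the conditions of step 5 (the phenols are silylated in the flask and freed on work-up) returns to 14.

Step 4. The liberated α-aminoketone could self-condense (dihydropyrazine formation and oxidation) faster than it is guanylated, and cyanamide could oligomerise at 95 °C. The fallback separates guanylation from ring closure. It sets out from 6: N,N'-di-Boc-N''-triflylguanidine and Et3N in CH2Cl2 at 0 °C should give the isolable di-tert-butyl {[3-(4-methoxyphenyl)-2-oxopropyl](methyl)amino}methylylidenedicarbamate (the N,N'-di-Boc guanidine) F9. TFA in CH2Cl2 then removes both Boc groups and cyclodehydrates, returning to 8.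

Step 5. Silyl transfer to the amidine nitrogens could stall the addition, the amine could attack the wrong carbonyl of the silylated trione, and the imino-hydantoin could open hydrolytically on work-up. The fallback builds the dehydrohydantoin ring stepwise. It sets out from 8: ethyl 2-ethoxy-2-iminoacetate should give ethyl 2-imino-2-{[4-(4-methoxybenzyl)-1-methyl-1H-imidazol-2-yl]amino}acetate F10. Methyl isocyanate should carbamoylate the terminal imine nitrogen to give ethyl 2-{[4-(4-methoxybenzyl)-1-methyl-1H-imidazol-2-yl]amino}-2-[(methylcarbamoyl)imino]acetate F11. DBU then closes the ring by attack of the N-methyl urea nitrogen on the ester, returning to 11.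

**Further compounds**

F1 | step 6 | N'-[4-(4-methoxybenzyl)-1-methyl-1H-imidazol-2-yl]-N,N-dimethylformimidamide | COc1ccc(Cc2cn(C)c(N=CN(C)C)n2)cc1
F2 | step 6 | N'-[5-bromo-4-(4-methoxybenzyl)-1-methyl-1H-imidazol-2-yl]-N,N-dimethylformimidamide | COc1ccc(Cc2nc(N=CN(C)C)n(C)c2Br)cc1
F3 | step 6 | 2,3-dimethoxybenzene-1,4-diol | COc1c(O)ccc(O)c1OC
F4 | step 6 | 2,3-dimethoxy-1,4-bis(methoxymethoxy)benzene | COCOc1ccc(OCOC)c(OC)c1OC
F5 | step 6 | 3,4-dimethoxy-2,5-bis(methoxymethoxy)benzaldehyde | COCOc1cc(C=O)c(OCOC)c(OC)c1OC
F6 | step 6 | N'-[5-{[3,4-dimethoxy-2,5-bis(methoxymethoxy)phenyl](hydroxy)methyl}-4-(4-methoxybenzyl)-1-methyl-1H-imidazol-2-yl]-N,N-dimethylformimidamide (racemic) | COc1ccc(Cc2nc(N=CN(C)C)n(C)c2C(O)c2cc(OCOC)c(OC)c(OC)c2OCOC)cc1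
F7 | step 6 | N'-[5-(2,5-dihydroxy-3,4-dimethoxybenzyl)-4-(4-methoxybenzyl)-1-methyl-1H-imidazol-2-yl]-N,N-dimethylformimidamide | COc1ccc(Cc2nc(N=CN(C)C)n(C)c2Cc2cc(O)c(OC)c(OC)c2O)cc1
F8 | step 6 | 2-{[2-amino-4-(4-methoxybenzyl)-1-methyl-1H-imidazol-5-yl]methyl}-5,6-dimethoxybenzene-1,4-diol | COc1ccc(Cc2nc(N)n(C)c2Cc2cc(O)c(OC)c(OC)c2O)cc1
F9 | step 4 | di-tert-butyl {[3-(4-methoxyphenyl)-2-oxopropyl](methyl)amino}methylylidenedicarbamate | COc1ccc(CC(=O)CN(C)C(=NC(=O)OC(C)(C)C)NC(=O)OC(C)(C)C)cc1
F10 | step 5 | ethyl 2-imino-2-{[4-(4-methoxybenzyl)-1-methyl-1H-imidazol-2-yl]amino}acetate | CCOC(=O)C(=N)Nc1nc(Cc2ccc(OC)cc2)cn1C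
F11 | step 5 | ethyl 2-{[4-(4-methoxybenzyl)-1-methyl-1H-imidazol-2-yl]amino}-2-[(methylcarbamoyl)imino]acetate | CCOC(=O)C(=NC(=O)NC)Nc1nc(Cc2ccc(OC)cc2)cn1C
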